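**Retrosynthetic overview**

1. Target ⇒ MOM removal and ortho-hydroxylation at C3' of a ring B phenol ⇒ aromatic Claisen rearrangement of a 4'-O-prenyl isoflavan (puts the 1,1-dimethylallyl group on C5').
2. Ring C (the pyran, the only ring that is built, closed after the stereocentre exists) ⇒ O1–C8a bond by intramolecular SNAr of a primary alkoxide on an ortho-fluoroarene (ring A).
3. Key bond C3–C1' ⇒ photochemical, stereoinvertive 1,2-shift of ring B from a ketone carbonyl to the neighbouring C–Cl carbon (α-chloro ketone → methyl 2,3-diarylpropanoate).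
4. α-Chloro ketone ⇒ ring B aryl Grignard + (S)-α-chloro Weinreb amide ⇒ (R)-α-hydroxy Weinreb amide (Appel inversion).
5. (R)-α-Hydroxy amide ⇒ methyl (R)-glycidate (chiral pool, L-serine series; supplies C2, C3, C4) + ring A aryl Grignard (copper-catalysed opening at CH2); rings A and B are bought as arenes.

Assumption: 4-bromo-3-fluorophenol, 4-bromo-3-methoxyphenol, prenyl bromide and methyl (R)-glycidate are taken as catalogue compounds; isoflavan numbering (O1, C2, C3, C4, C4a to C8a, primed numbers for ring B) is used throughout.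

**Route**

Step 1
Reactants: 1 4-bromo-3-fluorophenol
Product: 2 1-bromo-2-fluoro-4-(methoxymethoxy)benzene
Conditions: NaH, MOMCl, DMF, 0 °C to rt
Reagents that add atoms: chloromethyl methyl ether (MOMCl), COCCl
Why: Williamson O-alkylation of the sodium phenoxide gives a MOM ether that tolerates the organomagnesium, hydride and strong-base steps and is removed last under mild acid.

Step 2
Reactants: 3 4-bromo-3-methoxyphenol; 4 1-bromo-3-methylbut-2-ene (prenyl bromide)
Product: 5 1-bromo-2-methoxy-4-[(3-methylbut-2-en-1-yl)oxy]benzene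
Conditions: K2CO3, acetone, 50 °C
Reagents that add atoms: none
Why: Williamson etherification of the single phenol puts the prenyl ether on the future O4', where it later delivers the 1,1-dimethylallyl group by Claisen rearrangement and keeps the ketone of step 6 from being a free para-hydroxyphenyl ketone.

Step 3
Reactants: 2 1-bromo-2-fluoro-4-(methoxymethoxy)benzene; 6 methyl (2R)-oxirane-2-carboxylate (methyl (R)-glycidate)
Product: 9 (2R)-3-[2-fluoro-4-(methoxymethoxy)phenyl]-2-hydroxy-N-methoxy-N-methylpropanamide, via arylmagnesium bromide 7 (not isolated), via hydroxy ester 8 (not isolated)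
Conditions: Mg turnings, LiCl, THF, 0–10 °C; then CuI (10 mol %), 6, −40 °C; then MeNHOMe·HCl, i-PrMgCl, −20 to 0 °C
Reagents that add atoms: N,O-dimethylhydroxylamine hydrochloride, CNOC.Cl
Why: Copper-catalysed Grignard opening of the epoxide at its CH2 carbon leaves the bought stereocentre untouched (R kept; it becomes C3 of the target), and the chloromagnesium amide of MeNHOMe then converts the ester into the Weinreb amide by aminolysis in the same pot.

Step 4
Reactants: 9 (2R)-3-[2-fluoro-4-(methoxymethoxy)phenyl]-2-hydroxy-N-methoxy-N-methylpropanamide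
Product: 10 (2S)-2-chloro-3-[2-fluoro-4-(methoxymethoxy)phenyl]-N-methoxy-N-methylpropanamide
Conditions: PPh3, N-chlorosuccinimide, THF, 0 °C to rt
Reagents that add atoms: N-chlorosuccinimide, ClN1C(=O)CCC1=O
Why: Appel-type chlorination, in which chloride displaces the alkoxyphosphonium group by SN2 next to the amide carbonyl, so the bought centre is inverted cleanly from R to S.

Step 5
Reactants: 5 1-bromo-2-methoxy-4-[(3-methylbut-2-en-1-yl)oxy]benzene; 10 (2S)-2-chloro-3-[2-fluoro-4-(methoxymethoxy)phenyl]-N-methoxy-N-methylpropanamide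
Product: 12 (2S)-2-chloro-3-[2-fluoro-4-(methoxymethoxy)phenyl]-1-{2-methoxy-4-[(3-methylbut-2-en-1-yl)oxy]phenyl}propan-1-one, via arylmagnesium bromide 11 (not isolated)
Conditions: 5, Mg turnings, LiCl, THF, 25 °C; then 10, THF, −20 to 0 °C; aq. NH4Cl
Reagents that add atoms: none
Why: Weinreb ketone synthesis, in which the chelated tetrahedral adduct survives until work-up so only one aryl group adds, and at −20 °C the C–Cl centre is not enolised (S kept).

Step 6
Reactants: 12 (2S)-2-chloro-3-[2-fluoro-4-(methoxymethoxy)phenyl]-1-{2-methoxy-4-[(3-methylbut-2-en-1-yl)oxy]phenyl}propan-1-one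
Product: 13 methyl (2S)-3-[2-fluoro-4-(methoxymethoxy)phenyl]-2-{2-methoxy-4-[(3-methylbut-2-en-1-yl)oxy]phenyl}propanoate
Conditions: hν (310 nm LEDs, Pyrex), MeOH–MeCN 1:3 (0.01 M), propylene oxide (10 equiv), Ar, 10 °C
Reagents that add atoms: methanol, CO
Why: Proposed new method: direct excitation of the 2,4-dialkoxyphenyl ketone populates a charge-transfer ππ* state in which the C–Cl bond ionises with help from the ipso carbon of electron-rich ring B, which attacks the α-carbon from the face opposite to chloride (aryl-bridged, cyclopropanone-like ion pair), and collapse to the acylium ion followed by capture by methanol gives the ester, so the C3–C1' bond forms with inversion at carbon and the (S)-chloride gives the (S)-aryl centre of the target (the descriptor stays S because the priorities change); the closest known reaction type is the photochemical 1,2-aryl shift of simple 2-chloropropiophenones to 2-arylpropanoic acids (a photo-Favorskii-type rearrangement) and the thermal Lewis-acid-induced 1,2-aryl shift of α-halo ketals, neither shown for a β-aryl α-chloro ketone with a dialkoxyphenyl migrating group and alcohol capture.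

Step 7
Reactants: 13 methyl (2S)-3-[2-fluoro-4-(methoxymethoxy)phenyl]-2-{2-methoxy-4-[(3-methylbut-2-en-1-yl)oxy]phenyl}propanoate
Product: 14 (2S)-3-[2-fluoro-4-(methoxymethoxy)phenyl]-2-{2-methoxy-4-[(3-methylbut-2-en-1-yl)oxy]phenyl}propan-1-ol
Conditions: LiAlH4, THF, 0 °C
Reagents that add atoms: none
Why: Hydride reduction of the ester to the primary alcohol is fast at 0 °C, so the α-aryl centre is not epimerised, and the aryl fluoride, MOM ether and prenyl ether are inert.

Step 8
Reactants: 14 (2S)-3-[2-fluoro-4-(methoxymethoxy)phenyl]-2-{2-methoxy-4-[(3-methylbut-2-en-1-yl)oxy]phenyl}propan-1-ol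
Product: 15 (3S)-7-(methoxymethoxy)-3-{2-methoxy-4-[(3-methylbut-2-en-1-yl)oxy]phenyl}-3,4-dihydro-2H-1-benzopyran
Conditions: KOt-Bu, THF–DMF 4:1, 65 °C
Reagents that add atoms: none
Why: Intramolecular SNAr (6-exo) of the potassium alkoxide on the ortho-fluoroarene closes ring C through O1–C8a without touching the stereocentre.

Step 9
Reactants: 15 (3S)-7-(methoxymethoxy)-3-{2-methoxy-4-[(3-methylbut-2-en-1-yl)oxy]phenyl}-3,4-dihydro-2H-1-benzopyran
Product: 16 4-[(3S)-7-(methoxymethoxy)-3,4-dihydro-2H-1-benzopyran-3-yl]-5-methoxy-2-(2-methylbut-3-en-2-yl)phenol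
Conditions: N,N-diethylaniline, 185 °C, sealed tube
Reagents that add atoms: none
Why: Aromatic Claisen rearrangement, a [3,3] shift that moves the prenyl group from O4' to the less hindered ortho carbon C5' with allyl inversion (C3' is flanked by OMe; the para position is blocked), then tautomerises to the 1,1-dimethylallyl phenol.

Step 10
Reactants: 16 4-[(3S)-7-(methoxymethoxy)-3,4-dihydro-2H-1-benzopyran-3-yl]-5-methoxy-2-(2-methylbut-3-en-2-yl)phenol
Product: 18 4-[(3S)-7-(methoxymethoxy)-3,4-dihydro-2H-1-benzopyran-3-yl]-3-methoxy-6-(2-methylbut-3-en-2-yl)benzene-1,2-diol, via ortho-quinone 17 (not isolated)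
Conditions: 2-iodoxybenzoic acid (IBX), DMF, 0 °C to rt; then aq. Na2S2O4
Reagents that add atoms: 2-iodoxybenzoic acid (IBX), OI1(=O)OC(=O)c2ccccc12
Why: Regioselective phenol ortho-oxygenation, in which the phenol binds pentavalent iodine and oxygen is delivered within the complex to the only free ortho C–H (C3'), and the resulting ortho-quinone is reduced at once by Na2S2O4 to the catechol; ring A is a MOM ether, not a phenol, and is not attacked.

Step 11
Reactants: 18 4-[(3S)-7-(methoxymethoxy)-3,4-dihydro-2H-1-benzopyran-3-yl]-3-methoxy-6-(2-methylbut-3-en-2-yl)benzene-1,2-diol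
Product: 19 4-[(3S)-7-hydroxy-3,4-dihydro-2H-1-benzopyran-3-yl]-3-methoxy-6-(2-methylbut-3-en-2-yl)benzene-1,2-diol (the target)
Conditions: 2 M HCl, MeOH, 40 °C, Ar
Reagents that add atoms: none
Why: Acid-catalysed acetal exchange with methanol removes the MOM group under conditions mild enough for the catechol, the 1,1-dimethylallyl group and the C3 stereocentre.

**Compound list**

1 | 4-bromo-3-fluorophenol | Oc1ccc(Br)c(F)c1 | starting material
2 | 1-bromo-2-fluoro-4-(methoxymethoxy)benzene | COCOc1ccc(Br)c(F)c1 | intermediate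
3 | 4-bromo-3-methoxyphenol | COc1cc(O)ccc1Br | starting material
4 | 1-bromo-3-methylbut-2-ene (prenyl bromide) | CC(C)=CCBr | starting material
5 | 1-bromo-2-methoxy-4-[(3-methylbut-2-en-1-yl)oxy]benzene | COc1cc(OCC=C(C)C)ccc1Br | intermediate
6 | methyl (2R)-oxirane-2-carboxylate (methyl (R)-glycidate) | COC(=O)[C@H]1CO1 | starting material
7 | [2-fluoro-4-(methoxymethoxy)phenyl]magnesium bromide (formed in the flask) | COCOc1ccc([Mg]Br)c(F)c1 | intermediate
8 | methyl (2R)-3-[2-fluoro-4-(methoxymethoxy)phenyl]-2-hydroxypropanoate (present as its bromomagnesium alkoxide, not isolated) | COC(=O)[C@H](O)Cc1ccc(OCOC)cc1F | intermediate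
9 | (2R)-3-[2-fluoro-4-(methoxymethoxy)phenyl]-2-hydroxy-N-methoxy-N-methylpropanamide | CON(C)C(=O)[C@H](O)Cc1ccc(OCOC)cc1F | intermediate
10 | (2S)-2-chloro-3-[2-fluoro-4-(methoxymethoxy)phenyl]-N-methoxy-N-methylpropanamide | CON(C)C(=O)[C@@H](Cl)Cc1ccc(OCOC)cc1F | intermediate
11 | {2-methoxy-4-[(3-methylbut-2-en-1-yl)oxy]phenyl}magnesium bromide (formed in the flask) | COc1cc(OCC=C(C)C)ccc1[Mg]Br | intermediate
12 | (2S)-2-chloro-3-[2-fluoro-4-(methoxymethoxy)phenyl]-1-{2-methoxy-4-[(3-methylbut-2-en-1-yl)oxy]phenyl}propan-1-one | COc1cc(OCC=C(C)C)ccc1C(=O)[C@@H](Cl)Cc1ccc(OCOC)cc1F | intermediate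
13 | methyl (2S)-3-[2-fluoro-4-(methoxymethoxy)phenyl]-2-{2-methoxy-4-[(3-methylbut-2-en-1-yl)oxy]phenyl}propanoate | COC(=O)[C@H](c1ccc(OCC=C(C)C)cc1OC)Cc1ccc(OCOC)cc1F | intermediate
14 | (2S)-3-[2-fluoro-4-(methoxymethoxy)phenyl]-2-{2-methoxy-4-[(3-methylbut-2-en-1-yl)oxy]phenyl}propan-1-ol | OC[C@H](c1ccc(OCC=C(C)C)cc1OC)Cc1ccc(OCOC)cc1F | intermediate
15 | (3S)-7-(methoxymethoxy)-3-{2-methoxy-4-[(3-methylbut-2-en-1-yl)oxy]phenyl}-3,4-dihydro-2H-1-benzopyran | COCOc1ccc2C[C@H](COc2c1)c1ccc(OCC=C(C)C)cc1OC | intermediate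
16 | 4-[(3S)-7-(methoxymethoxy)-3,4-dihydro-2H-1-benzopyran-3-yl]-5-methoxy-2-(2-methylbut-3-en-2-yl)phenol | COCOc1ccc2C[C@H](COc2c1)c1cc(C(C)(C)C=C)c(O)cc1OC | intermediate
17 | 4-[(3S)-7-(methoxymethoxy)-3,4-dihydro-2H-1-benzopyran-3-yl]-3-methoxy-6-(2-methylbut-3-en-2-yl)cyclohexa-3,5-diene-1,2-dione (ortho-quinone, formed in the flask) | COCOc1ccc2C[C@H](COc2c1)C1=C(OC)C(=O)C(=O)C(C(C)(C)C=C)=C1 | intermediate
18 | 4-[(3S)-7-(methoxymethoxy)-3,4-dihydro-2H-1-benzopyran-3-yl]-3-methoxy-6-(2-methylbut-3-en-2-yl)benzene-1,2-diol | COCOc1ccc2C[C@H](COc2c1)c1cc(C(C)(C)C=C)c(O)c(O)c1OC | intermediate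
19 | 4-[(3S)-7-hydroxy-3,4-dihydro-2H-1-benzopyran-3-yl]-3-methoxy-6-(2-methylbut-3-en-2-yl)benzene-1,2-diol | C=CC(C)(C)c1cc([C@H]2COc3cc(O)ccc3C2)c(OC)c(O)c1O | target

**Step count and risks**

Total: 11 steps. Longest linear sequence: 10 steps (steps 1 and 3 to 11, from 4-bromo-3-fluorophenol).

The three steps most likely to fail:

The ketone formation of step 5 can fail through enolisation of 10 by the basic Grignard reagent, which would erode the ee or eliminate HCl to the cinnamamide. Fallback, with the order of events changed: set out from 9 and add 11 (2.3 equiv, THF, −20 °C) to the free hydroxy amide to get the α-hydroxy ketone (2R)-3-[2-fluoro-4-(methoxymethoxy)phenyl]-2-hydroxy-1-{2-methoxy-4-[(3-methylbut-2-en-1-yl)oxy]phenyl}propan-1-one F1. Chlorinating it with inversion (PPh3, N-chlorosuccinimide, CH2Cl2, −20 °C, short contact time) comes back to the route at 12.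

The photochemical aryl shift of step 6 is the proposed new step and the least certain. It can fail in three ways:
- homolysis of the C–Cl bond instead of assisted ionisation, giving the dechlorinated ketone and partial loss of configuration;
- quenching of the excited ketone, or competing phenonium participation, by the alkoxy-substituted ring A;
- light-induced cleavage of the prenyl ether.

Fallback with known chemistry: set out from 12 and convert it with HC(OMe)3 and a trace of camphorsulfonic acid in MeOH into the dimethyl ketal 1-{(2S)-2-chloro-3-[2-fluoro-4-(methoxymethoxy)phenyl]-1,1-dimethoxypropyl}-2-methoxy-4-[(3-methylbut-2-en-1-yl)oxy]benzene F2. The thermal silver-assisted 1,2-aryl shift of this α-halo ketal (AgBF4, CaCO3, MeOH, 50 °C) is stereospecific with inversion, and aqueous work-up comes back to the route at ester 13.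

The ortho-oxygenation of step 10 can fail by over-oxidation, or by tautomerisation of ortho-quinone 17 to a quinone methide through its C3–H, which would erase the stereocentre. Fallback that avoids any quinone: set out from 16 and ortho-formylate the phenol at C3' (MgCl2, Et3N, paraformaldehyde, MeCN, 80 °C) to get 2-hydroxy-6-methoxy-5-[(3S)-7-(methoxymethoxy)-3,4-dihydro-2H-1-benzopyran-3-yl]-3-(2-methylbut-3-en-2-yl)benzaldehyde F3. Dakin oxidation (H2O2, NaOH, THF–H2O, 0 °C) then comes back to the route at 18.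

**Further compounds**

F1 | step 5 | (2R)-3-[2-fluoro-4-(methoxymethoxy)phenyl]-2-hydroxy-1-{2-methoxy-4-[(3-methylbut-2-en-1-yl)oxy]phenyl}propan-1-one | COc1cc(OCC=C(C)C)ccc1C(=O)[C@H](O)Cc1ccc(OCOC)cc1F
F2 | step 6 | 1-{(2S)-2-chloro-3-[2-fluoro-4-(methoxymethoxy)phenyl]-1,1-dimethoxypropyl}-2-methoxy-4-[(3-methylbut-2-en-1-yl)oxy]benzene | COc1cc(OCC=C(C)C)ccc1C(OC)(OC)[C@@H](Cl)Cc1ccc(OCOC)cc1F
F3 | step 10 | 2-hydroxy-6-methoxy-5-[(3S)-7-(methoxymethoxy)-3,4-dihydro-2H-1-benzopyran-3-yl]-3-(2-methylbut-3-en-2-yl)benzaldehyde | COCOc1ccc2C[C@H](COc2c1)c1cc(C(C)(C)C=C)c(O)c(C=O)c1OC
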